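**Plan**
1. Retrosynthetic cuts, in order: the O7–Si and O4′–Si bonds; the C2–C1′ bond (aryl added to C2 of a chromone); the C8–C1″ bond, traced back to the O5–C1″ ether of a 5‑geranyloxychromone; then O5–C1″ (geraniol) and O7–Si.
2. Enabling feature: in ring A (the phloroglucinol ring) O1 is tied into the pyranone ring, O7 is silylated, and only O5, peri to the C4 carbonyl, carries the geranyl group. Its ortho carbon C4a is quaternary, C6 is the only open ortho carbon and C8 is para, so two consecutive [3,3] shifts (O5→C6→C8) can end only at C8 and return the chain linear.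
3. Forward order: rings A and C are bought together as the chromone; geranyl is tethered at O5 and relayed to C8; the oxygenated phenyl ring B is then added at C2, which turns the chromone into the flavanone; desilylation finishes the route.
4. Stereochemistry: C2 (S) is set by the chiral rhodium–diphosphine catalyst in the conjugate addition; the E C2″=C3″ bond comes from geraniol and is relayed through chair transition states.

Key step: step 3

Assumption: 5,7‑dihydroxychromone is taken as a purchasable compound, and the (S)‑enantiomer of the biaryl diphosphine is taken to deliver the aryl group to the face of C2 that gives the 2S product; if a test addition shows the opposite sense, the (R)‑ligand is used.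

(Geranyl = (2E)‑3,7‑dimethylocta‑2,6‑dien‑1‑yl; TIPS = triisopropylsilyl; TBS = tert‑butyldimethylsilyl.)

**Step 1**
Reactants: 1 5,7‑dihydroxychromone
Product: 2 5‑hydroxy‑7‑(triisopropylsilyloxy)chromone
Conditions: TIPSCl (1.1 equiv), imidazole (2.2 equiv), DMF, 0 °C to rt
Reagents that add atoms: triisopropylsilyl chloride, CC(C)[Si](Cl)(C(C)C)C(C)C
Why: The 7‑OH is the acidic, unhindered phenol (para to the C4 carbonyl) whereas the 5‑OH is hydrogen‑bonded to that carbonyl, so silylation of a phenol with one equivalent of the bulky chloride should stop at O7.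

**Step 2**
Reactants: 2 5‑hydroxy‑7‑(triisopropylsilyloxy)chromone; 3 geraniol
Product: 4 5‑(geranyloxy)‑7‑(triisopropylsilyloxy)chromone
Conditions: PPh3, DIAD, THF, 0 °C to rt
Reagents that add atoms: none
Why: Mitsunobu etherification of the chelated 5‑OH with a primary allylic alcohol should proceed by SN2 attack at C1″ under neutral conditions, which keeps the chain linear and E and leaves the 7‑O‑silyl ether in place.

**Step 3**
Reactants: 4 5‑(geranyloxy)‑7‑(triisopropylsilyloxy)chromone
Product: 7 8‑geranyl‑5‑hydroxy‑7‑(triisopropylsilyloxy)chromone, via ortho‑dienone 5 (not isolated), via para‑dienone 6 (not isolated)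
Conditions: Eu(fod)3 (10 mol%), PhCl, 80 °C, Ar
Reagents that add atoms: none
Why: Eu(III) binds the peri pair O5/C4=O and polarises the O5–C1″ bond, so the aryl geranyl ether should undergo an aromatic Claisen [3,3] shift to C6 (the only open ortho carbon, C4a being quaternary) to give ortho‑dienone 5, whose 1,5‑diene C1″=C2″–C3″–C6–C7=C8 then undergoes a Cope [3,3] shift that delivers the former O‑bound CH2 to C8, and enolisation of para‑dienone 6 restores the aromatic ring with O5 as the free phenol. The closest known reaction type is the Eu(fod)3‑catalysed para‑Claisen–Cope rearrangement of 5‑prenyloxyflavonoids to 8‑prenylflavonoids. No ring is closed; both shifts run through six‑membered chair transition states. No stereocentre remains in 7: the C6 and C3″ centres of 5 are transient and relay the E geometry of the C2″=C3″ bond, because a chair Claisen shift followed by a chair Cope shift returns the methyl group cis to C1″. The step needs C8 over C6 selectivity and retention of the E double bond: the first is secured because O5 is the only ring‑A oxygen that carries the chain, C8 is para to it, and in the aprotic medium the Cope shift of 5 is expected to outrun its enolisation; the second rests on the chair preference of both shifts.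

**Step 4**
Reactants: 7 8‑geranyl‑5‑hydroxy‑7‑(triisopropylsilyloxy)chromone; 8 4‑(tert‑butyldimethylsilyloxy)phenylboronic acid (3 equiv)
Product: 9 (2S)‑2‑[4‑(tert‑butyldimethylsilyloxy)phenyl]‑8‑geranyl‑5‑hydroxy‑7‑(triisopropylsilyloxy)chroman‑4‑one
Conditions: [RhCl(C2H4)2]2 (2.5 mol%), (S)‑MeO‑F12‑BIPHEP (5.5 mol%), aq KOH (10 mol%), toluene, 40 °C
Reagents that add atoms: none
Why: In this rhodium‑catalysed asymmetric 1,4‑addition of an arylboronic acid to a chromone (Hayashi–Miyaura reaction), the aryl–Rh(I) species should insert the C2=C3 bond on the face dictated by the C2‑symmetric diphosphine, which sets C2 as S by catalyst control, and water protonates the rhodium enolate, while the isolated trisubstituted alkenes and both silyl ethers stay inert.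

**Step 5**
Reactants: 9 (2S)‑2‑[4‑(tert‑butyldimethylsilyloxy)phenyl]‑8‑geranyl‑5‑hydroxy‑7‑(triisopropylsilyloxy)chroman‑4‑one
Product: 10 sophoraflavanone A
Conditions: TBAF (2.5 equiv), AcOH (2.5 equiv), THF, 0 °C
Reagents that add atoms: none
Why: Fluoride should cleave both aryl silyl ethers (desilylation), and the acetic acid buffer keeps the liberated 7‑ and 4′‑phenols protonated so that the flavanone does not open to the chalcone and C2 keeps its configuration, the geranyl chain being untouched.

**Compound list**
1 | 5,7‑dihydroxychromone (5,7‑dihydroxy‑4H‑chromen‑4‑one) | O=c1ccoc2cc(O)cc(O)c12 | starting material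
2 | 5‑hydroxy‑7‑(triisopropylsilyloxy)chromone | O=c1ccoc2cc(O[Si](C(C)C)(C(C)C)C(C)C)cc(O)c12 | intermediate
3 | geraniol, (2E)‑3,7‑dimethylocta‑2,6‑dien‑1‑ol | CC(C)=CCC/C(C)=C/CO | starting material
4 | 5‑(geranyloxy)‑7‑(triisopropylsilyloxy)chromone | O=c1ccoc2cc(O[Si](C(C)C)(C(C)C)C(C)C)cc(OC/C=C(\C)CCC=C(C)C)c12 | intermediate
5 | ortho‑dienone, rac‑(6R)‑6‑[(3R)‑3,7‑dimethylocta‑1,6‑dien‑3‑yl]‑7‑(triisopropylsilyloxy)‑6H‑chromene‑4,5‑dione (relative configuration expected from the chair Claisen shift; one enantiomer drawn) | O=C1[C@H]([C@](C)(CCC=C(C)C)C=C)C(O[Si](C(C)C)(C(C)C)C(C)C)=CC2=C1C(=O)C=CO2 | intermediate (not isolated)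
6 | para‑dienone, rac‑8‑geranyl‑7‑(triisopropylsilyloxy)‑8H‑chromene‑4,5‑dione (one enantiomer drawn) | O=C1C=C(O[Si](C(C)C)(C(C)C)C(C)C)[C@H](C/C=C(\C)CCC=C(C)C)C2=C1C(=O)C=CO2 | intermediate (not isolated)
7 | 8‑geranyl‑5‑hydroxy‑7‑(triisopropylsilyloxy)chromone | O=c1ccoc2c(C/C=C(\C)CCC=C(C)C)c(O[Si](C(C)C)(C(C)C)C(C)C)cc(O)c12 | intermediate
8 | 4‑(tert‑butyldimethylsilyloxy)phenylboronic acid | CC(C)(C)[Si](C)(C)Oc1ccc(B(O)O)cc1 | starting material
9 | (2S)‑2‑[4‑(tert‑butyldimethylsilyloxy)phenyl]‑8‑geranyl‑5‑hydroxy‑7‑(triisopropylsilyloxy)chroman‑4‑one | CC(C)=CCC/C(C)=C/Cc1c(O[Si](C(C)C)(C(C)C)C(C)C)cc(O)c2c1O[C@H](c1ccc(O[Si](C)(C)C(C)(C)C)cc1)CC2=O | intermediate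
10 | sophoraflavanone A, (2S)‑8‑geranyl‑5,7‑dihydroxy‑2‑(4‑hydroxyphenyl)chroman‑4‑one | CC(C)=CCC/C(C)=C/Cc1c(O)cc(O)c2c1O[C@H](c1ccc(O)cc1)CC2=O | target

**Step count and risks**
Total steps: 5. Longest linear sequence: 5.

Steps most likely to fail:

Step 3. The E geometry may erode if one of the two shifts passes through a boat transition state or if the Lewis acid opens an ion‑pair path. The sequence may also stop after the first shift by enolisation of the ortho‑dienone, which would leave a branched chain at C6, and the bulky silyl ether next to both migration termini may slow the relay. The fallback is a cross‑coupling that never touches the C2″=C3″ bond; it sets out from 2 and comes back at 7. The 5‑OH of 2 is capped with MOMCl and NaH in DMF to give 5‑(methoxymethoxy)‑7‑(triisopropylsilyloxy)chromone F1. With O5 etherified, electrophilic iodination with N‑iodosuccinimide in acetonitrile should go to C8, which is para to O5 and flanked only by O1 and O7, giving 8‑iodo‑5‑(methoxymethoxy)‑7‑(triisopropylsilyloxy)chromone F2. (E)‑Geranyltributylstannane F3 is made from commercial geranyl chloride and tributylstannyllithium in THF at −78 °C. A Stille coupling of F2 and F3 (Pd2(dba)3, tri(2‑furyl)phosphine, DMF, 80 °C) should give 8‑geranyl‑5‑(methoxymethoxy)‑7‑(triisopropylsilyloxy)chromone F4. Methanolysis of the peri acetal (PPTS, MeOH, 40 °C), which is the most labile group because of the neighbouring carbonyl, then gives 7.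

Step 4. Carbometalation of the electron‑rich chromone may be slow because its 5‑hydroxy‑4‑keto unit can bind rhodium as a chelate, and enantiopurity may be lost by reversible opening of the pyranone ring of the product in the basic aqueous phase. The fallback changes the order of events; it sets out from 4 and comes back at 9. The same rhodium‑catalysed addition of 8 is run on 4, which has no free phenol and no C8 substituent, to give (2S)‑2‑[4‑(tert‑butyldimethylsilyloxy)phenyl]‑5‑(geranyloxy)‑7‑(triisopropylsilyloxy)chroman‑4‑one F5. The Eu(fod)3‑catalysed Claisen–Cope relay is then carried out on this flavanone, the substrate class with the closest precedent, to give 9.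

Step 2. Etherification of the hydrogen‑bonded 5‑OH may be incomplete, with alkylation of the reduced azodicarboxylate or SN2′ attack (branched ether) competing. The fallback reverses the polarity of the union; it sets out from 2 and comes back at 4. The caesium phenoxide of 2 (Cs2CO3, acetone, rt) is alkylated with commercial geranyl bromide in a Williamson ether synthesis, which forms the same O5–C1″ bond by SN2 displacement at the primary allylic carbon.

**Further compounds**
F1 | step 3 | 5‑(methoxymethoxy)‑7‑(triisopropylsilyloxy)chromone | COCOc1cc(O[Si](C(C)C)(C(C)C)C(C)C)cc2occc(=O)c12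
F2 | step 3 | 8‑iodo‑5‑(methoxymethoxy)‑7‑(triisopropylsilyloxy)chromone | COCOc1cc(O[Si](C(C)C)(C(C)C)C(C)C)c(I)c2occc(=O)c12
F3 | step 3 | (E)‑geranyltributylstannane | CCCC[Sn](CCCC)(CCCC)C/C=C(\C)CCC=C(C)C
F4 | step 3 | 8‑geranyl‑5‑(methoxymethoxy)‑7‑(triisopropylsilyloxy)chromone | COCOc1cc(O[Si](C(C)C)(C(C)C)C(C)C)c(C/C=C(\C)CCC=C(C)C)c2occc(=O)c12
F5 | step 4 | (2S)‑2‑[4‑(tert‑butyldimethylsilyloxy)phenyl]‑5‑(geranyloxy)‑7‑(triisopropylsilyloxy)chroman‑4‑one | O=C1C[C@@H](c2ccc(O[Si](C)(C)C(C)(C)C)cc2)Oc2cc(O[Si](C(C)C)(C(C)C)C(C)C)cc(OC/C=C(\C)CCC=C(C)C)c21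
F0 | step 2 | none | none
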